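The readings come from a simulation from invented constants.

This flask, the north-west run, cannot have stopped for want of a charge: at 25.0 min it still held 43.3% of its starting material and 0.151 M of reagent. Yet its rate kept sinking.

| flask | starting material | reagent | free catalyst | temperature | remark | time |
|---|---|---|---|---|---|---|
| north-west | 0.39 M | 0.37 M | 20 mM | 90 °C | the very flask that is asked about, followed so far |  |
| west | 0.39 M | 0.74 M | 20 mM | 75 °C | run made earlier |  |
| flask | 0.39 M | 0.370 M | 20 mM | 90 °C |  | 30 min |

| run | time / min | target / % | starting material / % |
|---|---|---|---|
| north-west | 3.00 | 22.2 | 77.3 |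
| north-west | 8.00 | 41.1 | 58.7 |
| north-west | 15.0 | 51.6 | 48.3 |
| north-west | 25.0 | 56.1 | 43.3 |
| west | 0.333 | 1.0 | 98.0 |
| west | 0.417 | 1.0 | 97.5 |
| west | 1.00 | 4.2 | 94.3 |
| west | 3.00 | 14.5 | 84.9 |

(standard deviation of a reading: 0.3 percentage points)

- zeta: at 30 min add free catalyst, 50.0% of the amount charged, then wait 15 min
- theta: at 30 min add reagent, 100% of the amount charged, then wait 15 min
- epsilon: change nothing and wait 15 min more
- delta: at 30 min raise the temperature by 25 K, then wait 15 min
- beta: at 30 min take out 90% of the target then present, then wait 15 min

- removed target is counted in
- the earlier runs were read with a standard deviation of 0.3 percentage points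
- additions bring no volume worth counting

* target, in percent of the starting material first charged, at 30 min
* which option adds most target ("none" when 2 percentage points or less is all one gets) (zeta / theta / epsilon / delta / beta / none)
* target present, with what was taken out counted in, in percent of the starting material first charged, after delta
* target present, with what was taken out counted in, in percent of the starting material first charged, after beta

I wrote the rate as k·c², where c is the geometric mean of the starting material and reagent concentrations and k is a rate constant that carries the catalyst. Over successive intervals of this flask, k read 0.255 /M/min, then, after a gap, 0.148 /M/min and 0.0609 /M/min. The readings do not part a dying catalyst from an equilibrium, and I bet on the catalyst.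

Then I built a ladder. On the lowest rung, the west run had 1.5 percentage points missing at 1.00 min, which I took to be sitting on the catalyst. Next came the loss of k: its last two readings gave a loss constant λ of 0.104 /min, so a loss time of 9.60 min. The material time at the start, 1/(k·c), was 10.3 min, a little longer. The asked 30 min stood above both.

Now, 1/c climbs at rate k, and k shrinks by λ per minute. Dividing one by the other removes time: the climb still to come is k/λ. From the last interval, 1/c had a ceiling of 6.48 /M. The ceiling less 1/c at the start is the catalyst's reach, S = 3.85 /M.

So I expected this flask to stand at 56.5% at 30 min and to end near 57.8%. I reckoned that fresh catalyst at 50.0% of the charge adds half of S to the ceiling, and that this, spent in full, is 10 points. I chose zeta. I took the removal of target to touch neither k nor λ, so I put beta near that end too.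

The forecast said “I therefore read this as an equilibrium”: 57%, then theta, 53% after delta and 69.5% after beta.

    reagent + free catalyst ⇌ catalyst intermediate A (K = 5.50 /M, k = 0.298 /M/s, Ea = 60.0 kJ/mol, ΔH = −44.0 kJ/mol)
    starting material + catalyst intermediate A ⇌ catalyst intermediate B (K = 1.10 /M, k = 0.649 /M/s, Ea = 54.0 kJ/mol, ΔH = −38.0 kJ/mol)
    catalyst intermediate B → catalyst intermediate C (k = 0.291 /s, Ea = 99.0 kJ/mol)
    catalyst intermediate C ⇌ free catalyst + target (K = 8.51 M, k = 5.67 /s, Ea = 69.0 kJ/mol, ΔH = −16.0 kJ/mol)
    starting material → decomposition product (k = 2.33 × 10⁻⁶ /s, Ea = 128 kJ/mol)
    free catalyst → spent catalyst (k = 0.00302 /s, Ea = 99.0 kJ/mol)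
    (constants at 90 °C)

The flask gave 57.3%, and zeta added 10 points, against 2.4 points for theta, while delta ended at 57.5% and beta at 58.2%. In this flask, free catalyst had a half-life of 3.8 min by its path to spent catalyst alone, and the midpoint of the turnover up to 30 min of the step from starting material and catalyst intermediate A came at 4.27 min; at 30.0 min spent catalyst stood at 96.1% of the catalyst charged, beside 42.5% of the starting material charged. Scaled to 0.034 M of free catalyst, S gives an end near 69.4%, and at 30 min that neighbour flask stood at 71.1%.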